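**Assumption:** the SMILES carries no stereodescriptor and the molecule has no stereocentre, so the compound is made exactly as drawn; the hindered 7,1'-biaryl axis forms without control (racemic if it is configurationally stable).

**Retrosynthetic overview**
- The isoquinoline benzo ring (ring A) is disconnected last: target ⇒ O-methylation of a 7-naphthylisoquinolin-8-olate ⇒ benzannulation of an α-naphthyl ketone on a purchased 2,4,6-trimethylpyridine (the 4-methyl becomes C5, a formamide-acetal carbon becomes C6).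
- Key disconnection: the future biaryl bond C7–C1' is cut as a Csp3–Csp2 bond between the α-carbon of 3-acetyl-2,4,6-trimethylpyridine, used as an enolonium (trivalent-iodine enolate), and C4 of 1,8-dimethoxy-3-methylnaphthalene.
- The naphthalene comes from anionic annulation of an o-methallylbenzamide, made by directed ortho-metalation of N,N-diethyl-2-methoxybenzamide.
- Ring order: naphthalene carbocycle (step 2), pyridine ring (purchased), isoquinoline ring A (step 5).

**Step 1**
Reactants: 1 N,N-diethyl-2-methoxybenzamide; 2 3-bromo-2-methylprop-1-ene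
Product: 5 N,N-diethyl-2-methoxy-6-(2-methylprop-2-en-1-yl)benzamide, via aryllithium 3 (not isolated), via arylmagnesium bromide 4 (not isolated)
Conditions: s-BuLi (1.1 equiv), TMEDA, THF, −78 °C; MgBr2·OEt2, −78 → 0 °C; 2 (2 equiv), 0 °C → rt
Reagents that add atoms: none
Why: Directed ortho-metalation: the tertiary amide outranks OMe and its other ortho position is blocked, so lithiation occurs only at C6; Li→Mg exchange gives an aryl Grignard that is allylated cleanly by the symmetrical methallyl bromide.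

**Step 2**
Reactants: 5 N,N-diethyl-2-methoxy-6-(2-methylprop-2-en-1-yl)benzamide
Product: 7 1,8-dimethoxy-3-methylnaphthalene, via lithium naphtholate 6 (not isolated)
Conditions: LiN(i-Pr)2 (1.5 equiv), THF, −78 °C → rt; then DMPU, MeI (5 equiv), 0 °C → rt
Reagents that add atoms: iodomethane, CI
Why: Anionic aromatic annulation of an o-allylbenzamide: the benzylic/allylic anion attacks the amide carbonyl through its terminal carbon (six-membered ring), LiNEt2 is lost and the dienone tautomerises to the naphtholate, which is O-methylated in the same flask (Williamson).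

**Step 3**
Reactants: 8 1-(2,4,6-trimethylpyridin-3-yl)ethan-1-one
Product: 9 2,4,6-trimethyl-3-{1-[(trimethylsilyl)oxy]ethenyl}pyridine
Conditions: Me3SiOTf (1.05 equiv), Et3N (1.5 equiv), CH2Cl2, 0 °C, 30 min; pentane, filter, concentrate; used crude
Reagents that add atoms: trimethylsilyl trifluoromethanesulfonate, C[Si](C)(C)OS(=O)(=O)C(F)(F)F
Why: Soft enolisation/silyl enol ether formation at the only carbonyl-activated position (acetyl CH3); the picolyl methyls are far less acidic and the hindered nitrogen is silylated only reversibly.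

**Step 4 (key step)**
Reactants: 9 2,4,6-trimethyl-3-{1-[(trimethylsilyl)oxy]ethenyl}pyridine; 7 1,8-dimethoxy-3-methylnaphthalene
Product: 11 2-(4,5-dimethoxy-2-methylnaphthalen-1-yl)-1-(2,4,6-trimethylpyridin-3-yl)ethan-1-one, via enolonium 10 (not isolated)
Conditions: PhI(OH)OTs (0.95 equiv), BF3·OEt2 (2.5 equiv), CH2Cl2, −78 °C; 9 (1.0 equiv), 10 min; 7 (1.3 equiv), −78 → −20 °C; aq NaHCO3
Reagents that add atoms: none
Why: Proposed new method: BF3-activated PhI(OH)OTs converts 9 at −78 °C into the trivalent-iodine enolonium 10, whose α-CH2 is electrophilic with PhI as hypernucleofuge (the twisted, BF3-bound pyridyl ring is not conjugated, so 10 behaves like an alkyl methyl ketone enolonium); because no free oxidant remains when 7 is added, the naphthalene reacts by Friedel–Crafts substitution at C4 (para to OMe, ortho to CH3, its most electron-rich position; the small CH2 electrophile tolerates the flanking groups), joining a ketone α-carbon and an arene carbon that are both normally nucleophilic; the closest known reaction type is the two-stage umpolung α-arylation and α-allylation of silyl enol ethers through PhI(OH)OTs/BF3-derived enolonium species with indoles, pyrroles and allylsilanes; no stereocentre is formed.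

**Step 5**
Reactants: 11 2-(4,5-dimethoxy-2-methylnaphthalen-1-yl)-1-(2,4,6-trimethylpyridin-3-yl)ethan-1-one
Product: 14 7-(4,5-dimethoxy-2-methylnaphthalen-1-yl)-8-methoxy-1,3-dimethylisoquinoline, via enaminone 12 (not isolated), via potassium isoquinolinolate 13 (not isolated)
Conditions: t-BuOCH(NMe2)2 (1.5 equiv), toluene, 100 °C; evaporate; KOt-Bu (1.2 equiv), DMF, 60 °C; N2 sparge; MeI (1.3 equiv), 0 °C → rt
Reagents that add atoms: tert-butoxybis(dimethylamino)methane, CN(C)C(OC(C)(C)C)N(C)C; iodomethane, CI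
Why: Bredereck aminomethylenation of the doubly activated ArCH2C=O gives the enaminone; under equilibrating potassium base the γ-picolyl 4-CH3 (about 2 pKa units more acidic than the α-picolyl 2-CH3) adds to the enaminone β-carbon (intramolecular Michael addition–elimination, formally a 6π closure) and loss of Me2NH aromatises ring A to the isoquinolin-8-olate, which is trapped on oxygen by MeI (Williamson), avoiding isolation of the amphoteric phenol; the sp3–sp2 bond of step 4 becomes the biaryl axis, with no stereocentre.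

**Compound list**
1 | N,N-diethyl-2-methoxybenzamide | CCN(CC)C(=O)c1ccccc1OC | starting material
2 | 3-bromo-2-methylprop-1-ene | C=C(C)CBr | starting material
3 | [2-(diethylcarbamoyl)-3-methoxyphenyl]lithium | CCN(CC)C(=O)c1c(OC)cccc1[Li] | intermediate
4 | [2-(diethylcarbamoyl)-3-methoxyphenyl]magnesium bromide | CCN(CC)C(=O)c1c(OC)cccc1[Mg]Br | intermediate
5 | N,N-diethyl-2-methoxy-6-(2-methylprop-2-en-1-yl)benzamide | CCN(CC)C(=O)c1c(OC)cccc1CC(C)=C | intermediate
6 | lithium 8-methoxy-3-methylnaphthalen-1-olate | [Li+].[O-]c1cc(C)cc2cccc(OC)c12 | intermediate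
7 | 1,8-dimethoxy-3-methylnaphthalene | COc1cc(C)cc2cccc(OC)c12 | intermediate
8 | 1-(2,4,6-trimethylpyridin-3-yl)ethan-1-one (3-acetyl-2,4,6-collidine) | CC(=O)c1c(C)cc(C)nc1C | starting material
9 | 2,4,6-trimethyl-3-{1-[(trimethylsilyl)oxy]ethenyl}pyridine | C=C(O[Si](C)(C)C)c1c(C)cc(C)nc1C | intermediate
10 | 2-[phenyl(tosyloxy)-λ3-iodanyl]-1-(2,4,6-trimethylpyridin-3-yl)ethan-1-one (enolonium, drawn C-bound) | Cc1ccc(cc1)S(=O)(=O)OI(CC(=O)c1c(C)cc(C)nc1C)c1ccccc1 | intermediate
11 | 2-(4,5-dimethoxy-2-methylnaphthalen-1-yl)-1-(2,4,6-trimethylpyridin-3-yl)ethan-1-one | COc1cc(C)c(CC(=O)c2c(C)cc(C)nc2C)c2cccc(OC)c12 | intermediate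
12 | (E)-3-(dimethylamino)-2-(4,5-dimethoxy-2-methylnaphthalen-1-yl)-1-(2,4,6-trimethylpyridin-3-yl)prop-2-en-1-one (either alkene geometry cyclises) | CN(C)/C=C(/C(=O)c1c(C)cc(C)nc1C)c1c(C)cc(OC)c2c(OC)cccc12 | intermediate
13 | potassium 7-(4,5-dimethoxy-2-methylnaphthalen-1-yl)-1,3-dimethylisoquinolin-8-olate | [K+].[O-]c1c(-c2c(C)cc(OC)c3c(OC)cccc23)ccc2cc(C)nc(C)c12 | intermediate
14 | 7-(4,5-dimethoxy-2-methylnaphthalen-1-yl)-8-methoxy-1,3-dimethylisoquinoline (CNP0296065.0) | COc1c(-c2c(C)cc(OC)c3c(OC)cccc23)ccc2cc(C)nc(C)c12 | target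

**Totals**
Total step count: 5. Longest linear sequence: 4 (steps 1, 2, 4, 5); the pyridine branch is 3 steps (3, 4, 5).

**Steps most likely to fail, with fallbacks**

Step 4. The enolonium is short-lived, and the pyridine nitrogen may bind iodine or boron unproductively. Tosylate can capture the enolonium (α-tosyloxylation), residual oxidant can dimerise 7, and attack at C5 of 7 may compete with C4. The fallback replaces the iodane by a sulfur-stabilised α-acyl cation, which is not an oxidant and is well established with methoxyarenes. It sets out from compound 9 and comes back at compound 11. Sulfenylation of 9 with PhSCl (CH2Cl2, −78 °C) gives 2-(phenylsulfanyl)-1-(2,4,6-trimethylpyridin-3-yl)ethan-1-one F1. Chlorination with N-chlorosuccinimide (CCl4, rt) gives racemic 2-chloro-2-(phenylsulfanyl)-1-(2,4,6-trimethylpyridin-3-yl)ethan-1-one F2. SnCl4 (2.2 equiv, CH2Cl2, −40 → 0 °C) ionises F2 to the thionium ion, which alkylates 7 to racemic 2-(4,5-dimethoxy-2-methylnaphthalen-1-yl)-2-(phenylsulfanyl)-1-(2,4,6-trimethylpyridin-3-yl)ethan-1-one F3. Zn dust in AcOH removes the sulfur and returns 11.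

Step 5. The main risk is ring closure through the 2-methyl instead of the 4-methyl, which would give the quinolin-5-ol isomer. Aminomethylenation of the hindered CH2 may also be slow. The fallback removes the competing methyl and installs the C1 methyl last. It sets out from compound 7 and comes back at compound 14.
- Commercial 2-chloro-4,6-dimethylpyridine-3-carbonitrile (Cc1cc(C)nc(Cl)c1C#N) is treated with MeMgBr (toluene/THF, 60 °C) to give the bromomagnesium salt of 1-(2-chloro-4,6-dimethylpyridin-3-yl)ethan-1-imine F4, hydrolysed with aqueous HCl to 1-(2-chloro-4,6-dimethylpyridin-3-yl)ethan-1-one F5.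
- Me3SiOTf/Et3N gives 2-chloro-4,6-dimethyl-3-{1-[(trimethylsilyl)oxy]ethenyl}pyridine F6.
- PhI(OH)OTs/BF3·OEt2 at −78 °C gives 1-(2-chloro-4,6-dimethylpyridin-3-yl)-2-[phenyl(tosyloxy)-λ3-iodanyl]ethan-1-one F7, which is intercepted by 7 to give 1-(2-chloro-4,6-dimethylpyridin-3-yl)-2-(4,5-dimethoxy-2-methylnaphthalen-1-yl)ethan-1-one F8.
- t-BuOCH(NMe2)2 (open flask under N2 sweep to remove Me2NH) gives (E)-1-(2-chloro-4,6-dimethylpyridin-3-yl)-3-(dimethylamino)-2-(4,5-dimethoxy-2-methylnaphthalen-1-yl)prop-2-en-1-one F9.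
- KOt-Bu closes ring A through the only methyl that flanks the acyl group, giving potassium 1-chloro-7-(4,5-dimethoxy-2-methylnaphthalen-1-yl)-3-methylisoquinolin-8-olate F10.
- MeI gives 1-chloro-7-(4,5-dimethoxy-2-methylnaphthalen-1-yl)-8-methoxy-3-methylisoquinoline F11.
- Suzuki–Miyaura methylation (trimethylboroxine, Pd(dppf)Cl2, K2CO3, dioxane/H2O, 100 °C) gives 14.

Step 2. The cyclisation is reliable, but the lithium naphtholate is chelated by the peri-methoxy group and may resist methylation in the flask. The fallback sets out from compound 6 and comes back at compound 7. The reaction is quenched with aqueous NH4Cl and 8-methoxy-3-methylnaphthalen-1-ol F12 is isolated. It is then methylated as the neutral naphthol by Mitsunobu redox condensation (MeOH, PPh3, DIAD, THF, rt), which does not depend on the nucleophilicity of a metal naphtholate, to give 7.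

**Further compounds**
F1 | step 4 | 2-(phenylsulfanyl)-1-(2,4,6-trimethylpyridin-3-yl)ethan-1-one | O=C(CSc1ccccc1)c1c(C)cc(C)nc1C
F2 | step 4 | rac-2-chloro-2-(phenylsulfanyl)-1-(2,4,6-trimethylpyridin-3-yl)ethan-1-one | O=C(C(Cl)Sc1ccccc1)c1c(C)cc(C)nc1C
F3 | step 4 | rac-2-(4,5-dimethoxy-2-methylnaphthalen-1-yl)-2-(phenylsulfanyl)-1-(2,4,6-trimethylpyridin-3-yl)ethan-1-one | COc1cc(C)c(C(Sc2ccccc2)C(=O)c2c(C)cc(C)nc2C)c2cccc(OC)c12
F4 | step 5 | bromomagnesium salt of 1-(2-chloro-4,6-dimethylpyridin-3-yl)ethan-1-imine | CC(=N[Mg]Br)c1c(C)cc(C)nc1Cl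
F5 | step 5 | 1-(2-chloro-4,6-dimethylpyridin-3-yl)ethan-1-one | CC(=O)c1c(C)cc(C)nc1Cl
F6 | step 5 | 2-chloro-4,6-dimethyl-3-{1-[(trimethylsilyl)oxy]ethenyl}pyridine | C=C(O[Si](C)(C)C)c1c(C)cc(C)nc1Cl
F7 | step 5 | 1-(2-chloro-4,6-dimethylpyridin-3-yl)-2-[phenyl(tosyloxy)-λ3-iodanyl]ethan-1-one | Cc1ccc(cc1)S(=O)(=O)OI(CC(=O)c1c(C)cc(C)nc1Cl)c1ccccc1
F8 | step 5 | 1-(2-chloro-4,6-dimethylpyridin-3-yl)-2-(4,5-dimethoxy-2-methylnaphthalen-1-yl)ethan-1-one | COc1cc(C)c(CC(=O)c2c(C)cc(C)nc2Cl)c2cccc(OC)c12
F9 | step 5 | (E)-1-(2-chloro-4,6-dimethylpyridin-3-yl)-3-(dimethylamino)-2-(4,5-dimethoxy-2-methylnaphthalen-1-yl)prop-2-en-1-one | CN(C)/C=C(/C(=O)c1c(C)cc(C)nc1Cl)c1c(C)cc(OC)c2c(OC)cccc12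
F10 | step 5 | potassium 1-chloro-7-(4,5-dimethoxy-2-methylnaphthalen-1-yl)-3-methylisoquinolin-8-olate | [K+].[O-]c1c(-c2c(C)cc(OC)c3c(OC)cccc23)ccc2cc(C)nc(Cl)c12
F11 | step 5 | 1-chloro-7-(4,5-dimethoxy-2-methylnaphthalen-1-yl)-8-methoxy-3-methylisoquinoline | COc1c(-c2c(C)cc(OC)c3c(OC)cccc23)ccc2cc(C)nc(Cl)c12
F12 | step 2 | 8-methoxy-3-methylnaphthalen-1-ol | Oc1cc(C)cc2cccc(OC)c12
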